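Late in the maple run, which is the flask asked about, monomer in chains U fell from 11.8% at 2.50 min to 3.3% at 10.0 min while free monomer stood near 32.0%. I therefore wrote the loss of chains as s·U·F, with F the fraction of charged monomer still free, and read s = 0.497 /min.

the same everywhere: free monomer 20 mM; initiator 0.5 mol%
- maple: transfer agent 2 mM; the very flask that is asked about, followed so far
- flask: transfer agent 2.00 mM; time 25 min

maple run (percent of the free monomer charged)

| time / min | monomer in chains / % | free monomer / % |
|---|---|---|
| 0.167 | 14.0 | 79.1 |
| 0.500 | 18.3 | 60.5 |
| 2.50 | 11.8 | 36.3 |
| 10.0 | 3.3 | 32.0 |

(each reading ± 1 percentage point)

- in percentages every species weighs as the free monomer in it: one self-condensation product or side product counts as two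
- the earlier runs were read with a standard deviation of 1 percentage point
- steps under discussion: living end + transfer agent -> dead chain; 2 free monomer -> self-condensation product; free monomer + living end -> monomer in chains + living end; free monomer <-> dormant form; free monomer + monomer in chains -> side product; free monomer + initiator -> living end + monomer in chains

1. time, not beyond 25 min, at which the flask holds most monomer in chains
2. the amount of monomer in chains, in percent of the free monomer charged, at that time

Chains are gained at a·F, so F cancels from the balance and the top stands where a = s·U. Transfer agent outnumbers initiator 20.0 to one, so I took the death of living ends as pseudo-first-order, a = a₀·exp(−kt). The two early intervals gave a = 0.971 /min and 0.265 /min, hence the readings k = 5.19 /min and a₀ = 1.50 /min.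

Integrating the propagation rate in closed form gives the reach B = a₀/k = 0.289, the logarithmic bite that living ends take from free monomer before they die. By this route my reckoning puts 25.1% of the charge into chains. With U near the reading 18.3%, my top falls at 0.540 min.

The neighbouring flask with 3.4 mM of transfer agent looks nearly the same, but by this reckoning its living ends die 1.70 times as fast, so its B is 0.170. I therefore expected a lower top there. At the late F of the maple run, chains halve in 4.35 min, short against 25 min.

The forecast gave 0.5 min and 18.6%, saying “Later times only lose chains”; my time is slightly later.

The flask peaked at 0.524 min with 18.7%.

    living end + transfer agent → dead chain (kL = 47.0 /M/s)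
    2 free monomer → self-condensation product (k = 0.00140 /M/s)
    free monomer + living end → monomer in chains + living end, rate k3*[living end]*[free monomer] (k = 260 /M/s)
    free monomer ⇌ dormant form (K = 0.900, k = 0.00850 /s)
    free monomer + monomer in chains → side product (k = 0.490 /M/s)
    free monomer + initiator → living end + monomer in chains (k = 26.0 /M/s)

At 25.0 min side product in the flask stood at 45.0%, and since it weighs as two, with one of its two units from chains, the monomer that had entered chains came to 22.7%, below the 25.1% from B. For the neighbour with 3.4 mM, B gave 15.6%, and the same sum at 25.0 min came to 14.7%.

The earlier runs and the new flask stem from a simulated flask with made-up constants; scatter was added.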